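In a one-step world starting material and partner would give target from the first moment, but the oak run read 0% of target at 4.00 min beside 32.5% of open intermediate, so something stands between them.

| setting | oak | cedar | spring | midnight | dusk |
|---|---|---|---|---|---|
| starting material | 0.60 M | 0.80 M | 0.40 M | 0.40 M | 0.40 M |
| partner | 0.80 M | 0.80 M | 0.800 M | 1.20 M | 1.80 M |
| remark | run made earlier | run made earlier |  |  |  |
| time |  |  | 50 min | 50 min | 50 min |

- oak (time / min: starting material / %, target / %, open intermediate / %): 4.00: 67.1, 0, 32.5; 10.0: 37.0, 6.0, 57.0; 20.0: 14.6, 24.4, 61.9; 30.0: 4.9, 44.2, 52.3
- cedar (time / min: starting material / %, target / %, open intermediate / %): 8.00: 44.5, 3.5, 51.1; 15.0: 21.7, 13.8, 63.6; 25.0: 7.5, 30.9, 60.6; 30.0: 4.5, 39.7, 55.8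

(each reading ± 0.5 percentage points)

1. which of these there is most of at the end, counted by the starting material in it, spring (target / open intermediate / starting material)
2. which of these there is most of at the end, counted by the starting material in it, midnight (target / open intermediate / starting material)
3. which of these there is most of at the end, counted by the starting material in it, dusk (target / open intermediate / starting material)
4. final amount of the leader among these, as a percentage of the starting material charged, in spring
5. final amount of the leader among these, as a percentage of the starting material charged, in midnight
6. final amount of the leader among these, as a percentage of the starting material charged, in dusk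

- what was read earlier has a scatter of 0.5 percentage points, one standard deviation

How fast did starting material leave? The oak run gave me a first-order constant of 0.101 min⁻¹, and the cedar run, charged higher, read 0.104 min⁻¹. So I expected 0.652% of it left at 50 min.

How fast did open intermediate close to target? I wrote the balance of starting material, the limiting reagent of spring, midnight and dusk, where it was charged in a smaller amount than partner: target is the charge less starting material and open intermediate. Between its last two readings the oak run gained target at 0.0347 min⁻¹ of the mean open intermediate. This is the closing constant κ, a pseudo-first-order constant read in a run charged with c(partner) = 0.80 M; the cedar run read 0.0302 min⁻¹. It is slower than the first step, so open intermediate piled up in the oak run.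

What stood at 50 min? Both runs were charged with the same c(partner), so they could not show how κ follows it, and I assumed κ proportional to that charge. Treating κ as constant over a run, although it was read late in the oak run, two first-order steps in a row leave kA/(kA − κ) · (exp(−κt) − exp(−kAt)) as open intermediate. That gave me 25.9% in spring, 14.0% in midnight and 6.09% in dusk. By the balance, target came to 73.4%, 85.3% and 93.3%, ahead in each flask.

The forecast also named target in each flask, at 74%, 87% and 96%, somewhat above my figures, having concluded “so starting material inhibits”.

Spring, midnight and dusk gave 75.8%, 88.9% and 95.8% of target, the leader in each, so the forecast held. Spring also held 0.362% of over-reaction product at 50.0 min, which my balance did not count; that step's half-life of 58 h is long against 50 min, and it makes no difference to spring's target. Carried to the end of spring, κ's 25.9% of open intermediate stands against 23.1% found.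

    target → over-reaction product (k = 2.00 × 10⁻⁴ min⁻¹)
    starting material → open intermediate (k = 0.100 min⁻¹)
    open intermediate + second intermediate → target (k = 0.110 M⁻¹ min⁻¹)
    partner → second intermediate (k = 0.0400 min⁻¹)

For the neighbour of spring charged with 0.20 M of partner, my proportionality scales κ to 0.00867 min⁻¹, which leaves 70.2% of open intermediate and 29.1% of target at 50 min. Computed, that flask holds 72.2% of open intermediate and 27.0% of target, with open intermediate in the lead.

The numbers in the tables are calculated for substances that don't exist, and the scatter is random.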